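**Plan**

- Locants are those of the target oxolane: O1, C2 (aryl), C3 (CH2O‑stearoyl), C4 (benzyl), C5 (ring CH2). Ar = 4‑(benzyloxy)‑3‑methoxyphenyl.
- Cuts: the stearate C–O bond and the two ArO–benzyl bonds (end game); O1–C5, taken back to the acyl–oxygen bond of a γ‑lactone with C5 raised to the carbonyl level; C2–C3 (aldol); the C4–CH2Ar bond (Stobbe).
- Enabling feature: O1 on C2 stands 1,4 to C5 (O1–C2–C3–C4–C5) and C3 is α to its exocyclic carbon, so at the carboxyl level the ring is a γ‑aryl paraconic lactone. One aldol at C3 onto the aryl aldehyde puts an oxygen on C2 that closes onto a C5 ester.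
- Forward: Stobbe condensation joins the benzyl carbon to C4; asymmetric hydrogenation; imide formation; aldol/lactonization builds the only ring. Then the C3 acyl group becomes CH2OH, the C5 carbonyl becomes CH2 (lactol, silane), and stearoylation and debenzylation finish the route.
- Stereochemistry: C4 from rhodium‑catalyzed asymmetric hydrogenation; C2 and C3 from the oxazolidinone‑controlled syn‑aldol (syn becomes 2,3‑trans on the ring). Helpers removed later: the auxiliary (step 5) and the C5 carbonyl oxygen (steps 7 and 8).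

Key step: step 4

Assumption: compounds 1, 2, 6 and 17 are taken as commercial; the target is read as (2S,3R,4R) on the oxolane.

**Step 1**
Reactants: 1 4‑(benzyloxy)‑3‑methoxybenzaldehyde; 2 dimethyl succinate
Product: 4 (3E)‑4‑Ar‑3‑(methoxycarbonyl)but‑3‑enoic acid, via paraconic ester lactone 3 (not isolated)
Conditions: NaOMe, MeOH, reflux; then aq. HCl
Reagents that add atoms: none
Why: Stobbe condensation, in which the succinate enolate adds to the non‑enolizable aldehyde, the aldolate lactonizes to 3 and E1cB ring opening gives the half‑ester with the free acid on the CH2 carbon (future C3 side) and the ester on the future C5; no stereocenter is formed.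

**Step 2**
Reactants: 4 (3E)‑4‑Ar‑3‑(methoxycarbonyl)but‑3‑enoic acid
Product: 5 (3R)‑4‑Ar‑3‑(methoxycarbonyl)butanoic acid
Conditions: H2 (5 bar), [Rh(cod)((S,S)‑Et‑DuPHOS)]BF4 (1 mol%), NaOMe (0.1 equiv), MeOH, rt
Reagents that add atoms: none
Why: Rhodium–bisphospholane asymmetric hydrogenation of an itaconate‑type half‑ester, in which carboxylate and alkene chelate the metal and the ligand antipode is the one expected to deliver the R center (future C4); aryl benzyl ethers should be inert to the homogeneous catalyst.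

**Step 3**
Reactants: 5 (3R)‑4‑Ar‑3‑(methoxycarbonyl)butanoic acid; 6 (4S)‑4‑benzyl‑1,3‑oxazolidin‑2‑one
Product: 8 methyl (2R)‑2‑(Ar‑methyl)‑4‑[(4S)‑4‑benzyl‑2‑oxo‑1,3‑oxazolidin‑3‑yl]‑4‑oxobutanoate, via mixed pivalic anhydride 7 (not isolated)
Conditions: t‑BuCOCl, Et3N, THF, −20 °C; then LiCl, 6, −20 °C to rt
Reagents that add atoms: none
Why: N‑acylation of the oxazolidinone through the mixed pivalic anhydride (attack at the less hindered carbonyl), which should leave the C4 center and the methyl ester untouched.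

**Step 4**
Reactants: 8 methyl (2R)‑2‑(Ar‑methyl)‑4‑[(4S)‑4‑benzyl‑2‑oxo‑1,3‑oxazolidin‑3‑yl]‑4‑oxobutanoate; 1 4‑(benzyloxy)‑3‑methoxybenzaldehyde
Product: 11 (4S)‑4‑benzyl‑3‑{[(2S,3S,4R)‑2‑Ar‑4‑(Ar‑methyl)‑5‑oxooxolan‑3‑yl]carbonyl}‑1,3‑oxazolidin‑2‑one, via Z‑boron enolate 9 (not isolated), via syn‑aldol adduct 10 (not isolated)
Conditions: n‑Bu2BOTf, i‑Pr2NEt, CH2Cl2, 0 °C; 1, −78 to 0 °C; pH 7 buffer, MeOH, 30% H2O2, 0 °C; then PPTS (cat.), CH2Cl2, rt
Reagents that add atoms: none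
Why: n‑Bu2BOTf/i‑Pr2NEt should enolize only the imide CH2 (future C3) to the Z‑boron enolate 9, which adds to aldehyde 1 through a closed chair transition state with the auxiliary carbonyl turned away from the enolate oxygen, so that the aldehyde meets the enolate face opposite to the auxiliary benzyl group; the C2 hydroxyl of 10 then attacks the methyl ester five atoms away and expels methanol (addition–elimination), which makes the O1–C5 bond and the ring. The closest known reaction type is the Evans syn‑aldol/lactonization of 3‑substituted succinyl oxazolidinones to paraconic‑type γ‑lactones. The ring closes in the 5‑exo‑trig mode. C2 and C3 are set by the (S)‑auxiliary through the Z‑enolate and the chair; the syn relation of hydroxyl and C4 branch becomes the 2,3‑trans relation of aryl and acyl groups on the ring, while C4 (R, from step 2) is not touched and ends cis to the acyl group. The step needs enolization of the imide and not of the ester α‑CH (secured by soft boron enolization), dominance of the auxiliary over the resident C4 center, and closure onto C5 only (the other acyl carbon within reach would give a four‑membered ring).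

**Step 5**
Reactants: 11 (4S)‑4‑benzyl‑3‑{[(2S,3S,4R)‑2‑Ar‑4‑(Ar‑methyl)‑5‑oxooxolan‑3‑yl]carbonyl}‑1,3‑oxazolidin‑2‑one
Product: 12 (3R,4R,5S)‑5‑Ar‑3‑(Ar‑methyl)‑4‑(hydroxymethyl)oxolan‑2‑one
Conditions: NaBH4, THF/H2O (3:1), 0 °C to rt
Reagents that add atoms: none
Why: Borohydride reductive cleavage of an N‑acyl oxazolidinone, in which the exocyclic imide carbonyl is much more electrophilic than the γ‑lactone and should be taken to the primary alcohol with release of 6; no stereocenter changes.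

**Step 6**
Reactants: 12 (3R,4R,5S)‑5‑Ar‑3‑(Ar‑methyl)‑4‑(hydroxymethyl)oxolan‑2‑one
Product: 13 (3R,4R,5S)‑5‑Ar‑3‑(Ar‑methyl)‑4‑{[tert‑butyl(diphenyl)silyl]oxymethyl}oxolan‑2‑one
Conditions: t‑BuPh2SiCl, imidazole, CH2Cl2, 0 °C to rt
Reagents that add atoms: tert‑butyl(chloro)diphenylsilane CC(C)(C)[Si](Cl)(c1ccccc1)c1ccccc1
Why: Imidazole‑promoted silylation of the primary alcohol, done at once because the free hydroxymethyl group could take over the lactone carbonyl by acyl migration, and needed so that O1 is the only oxygen able to hold C5 in steps 7 and 8.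

**Step 7**
Reactants: 13 (3R,4R,5S)‑5‑Ar‑3‑(Ar‑methyl)‑4‑{[tert‑butyl(diphenyl)silyl]oxymethyl}oxolan‑2‑one
Product: 14 (3R,4R,5S)‑5‑Ar‑3‑(Ar‑methyl)‑4‑{[tert‑butyl(diphenyl)silyl]oxymethyl}oxolan‑2‑ol (lactol, both C2 epimers)
Conditions: i‑Bu2AlH, CH2Cl2, −78 °C; aq. potassium sodium tartrate
Reagents that add atoms: none
Why: Partial reduction of a lactone to the lactol with i‑Bu2AlH at −78 °C (the aluminium hemiacetal does not collapse before work‑up); the cold, non‑basic medium should leave the C4 center next to the carbonyl untouched.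

**Step 8**
Reactants: 14 (3R,4R,5S)‑5‑Ar‑3‑(Ar‑methyl)‑4‑{[tert‑butyl(diphenyl)silyl]oxymethyl}oxolan‑2‑ol
Product: 15 tert‑butyl{[(2S,3R,4R)‑2‑Ar‑4‑(Ar‑methyl)oxolan‑3‑yl]methoxy}diphenylsilane
Conditions: Et3SiH, BF3·OEt2, CH2Cl2, −78 to −40 °C
Reagents that add atoms: none
Why: Ionic hydrogenation of a lactol (reductive deoxygenation), in which BF3 removes the anomeric hydroxyl and the cyclic oxocarbenium ion, still closed by the O1–C5 bond of step 4, takes hydride from Et3SiH at C5 (not stereogenic); at low temperature the benzylic C2–O1 bond should not ionize.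

**Step 9**
Reactants: 15 tert‑butyl{[(2S,3R,4R)‑2‑Ar‑4‑(Ar‑methyl)oxolan‑3‑yl]methoxy}diphenylsilane
Product: 16 [(2S,3R,4R)‑2‑Ar‑4‑(Ar‑methyl)oxolan‑3‑yl]methanol
Conditions: n‑Bu4NF, THF, 0 °C to rt
Reagents that add atoms: none
Why: Fluoride‑induced cleavage of the silyl ether (strong Si–F bond); oxolane and aryl benzyl ethers should be inert.

**Step 10**
Reactants: 16 [(2S,3R,4R)‑2‑Ar‑4‑(Ar‑methyl)oxolan‑3‑yl]methanol; 17 octadecanoyl chloride
Product: 18 [(2S,3R,4R)‑2‑Ar‑4‑(Ar‑methyl)oxolan‑3‑yl]methyl octadecanoate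
Conditions: Et3N, DMAP (cat.), CH2Cl2, 0 °C to rt
Reagents that add atoms: none
Why: DMAP‑catalyzed acylation (nucleophilic acyl substitution) of the only free hydroxyl; both phenols are still benzylated, so no selectivity problem should arise.

**Step 11**
Reactants: 18 [(2S,3R,4R)‑2‑Ar‑4‑(Ar‑methyl)oxolan‑3‑yl]methyl octadecanoate
Product: 19 [(2S,3R,4R)‑2‑(4‑hydroxy‑3‑methoxyphenyl)‑4‑[(4‑hydroxy‑3‑methoxyphenyl)methyl]oxolan‑3‑yl]methyl octadecanoate
Conditions: H2 (1 atm), 10% Pd/C, EtOAc, rt, stopped when 18 is consumed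
Reagents that add atoms: none
Why: Catalytic hydrogenolysis of the two aryl benzyl ethers, which should cleave far faster than the cyclic benzylic C2–O1 ether; ester and stereocenters are not touched.

**Compound list**

1 | 4‑(benzyloxy)‑3‑methoxybenzaldehyde | O=Cc1ccc(OCc2ccccc2)c(OC)c1 | starting material
2 | dimethyl succinate | COC(=O)CCC(=O)OC | starting material
3 | methyl 2‑Ar‑5‑oxooxolane‑3‑carboxylate (racemic Stobbe lactone, formed in the flask) | COC(=O)C1CC(=O)OC1c1ccc(OCc2ccccc2)c(OC)c1 | intermediate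
4 | (3E)‑4‑Ar‑3‑(methoxycarbonyl)but‑3‑enoic acid | OC(=O)C/C(=C\c1ccc(OCc2ccccc2)c(OC)c1)C(=O)OC | intermediate
5 | (3R)‑4‑Ar‑3‑(methoxycarbonyl)butanoic acid | OC(=O)C[C@@H](Cc1ccc(OCc2ccccc2)c(OC)c1)C(=O)OC | intermediate
6 | (4S)‑4‑benzyl‑1,3‑oxazolidin‑2‑one | O=C1N[C@@H](Cc2ccccc2)CO1 | starting material
7 | mixed anhydride of 5 with pivalic acid (formed in the flask) | CC(C)(C)C(=O)OC(=O)C[C@@H](Cc1ccc(OCc2ccccc2)c(OC)c1)C(=O)OC | intermediate
8 | methyl (2R)‑2‑(Ar‑methyl)‑4‑[(4S)‑4‑benzyl‑2‑oxo‑1,3‑oxazolidin‑3‑yl]‑4‑oxobutanoate | COC(=O)[C@H](Cc1ccc(OCc2ccccc2)c(OC)c1)CC(=O)N1[C@@H](Cc2ccccc2)COC1=O | intermediate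
9 | Z‑configured dibutylboron enolate of 8 (formed in the flask) | CCCCB(CCCC)O/C(=C\[C@@H](Cc1ccc(OCc2ccccc2)c(OC)c1)C(=O)OC)N1[C@@H](Cc2ccccc2)COC1=O | intermediate
10 | methyl (2R,3S)‑2‑(Ar‑methyl)‑3‑[(S)‑Ar(hydroxy)methyl]‑4‑[(4S)‑4‑benzyl‑2‑oxo‑1,3‑oxazolidin‑3‑yl]‑4‑oxobutanoate (syn‑aldol adduct, formed in the flask) | O=C(N1[C@@H](Cc2ccccc2)COC1=O)[C@H]([C@H](O)c1ccc(OCc2ccccc2)c(OC)c1)[C@@H](Cc1ccc(OCc2ccccc2)c(OC)c1)C(=O)OC | intermediate
11 | (4S)‑4‑benzyl‑3‑{[(2S,3S,4R)‑2‑Ar‑4‑(Ar‑methyl)‑5‑oxooxolan‑3‑yl]carbonyl}‑1,3‑oxazolidin‑2‑one | O=C(N1[C@@H](Cc2ccccc2)COC1=O)[C@H]1[C@@H](Cc2ccc(OCc3ccccc3)c(OC)c2)C(=O)O[C@@H]1c1ccc(OCc2ccccc2)c(OC)c1 | intermediate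
12 | (3R,4R,5S)‑5‑Ar‑3‑(Ar‑methyl)‑4‑(hydroxymethyl)oxolan‑2‑one | OC[C@H]1[C@@H](Cc2ccc(OCc3ccccc3)c(OC)c2)C(=O)O[C@@H]1c1ccc(OCc2ccccc2)c(OC)c1 | intermediate
13 | (3R,4R,5S)‑5‑Ar‑3‑(Ar‑methyl)‑4‑{[tert‑butyl(diphenyl)silyl]oxymethyl}oxolan‑2‑one | CC(C)(C)[Si](OC[C@H]1[C@@H](Cc2ccc(OCc3ccccc3)c(OC)c2)C(=O)O[C@@H]1c1ccc(OCc2ccccc2)c(OC)c1)(c1ccccc1)c1ccccc1 | intermediate
14 | (3R,4R,5S)‑5‑Ar‑3‑(Ar‑methyl)‑4‑{[tert‑butyl(diphenyl)silyl]oxymethyl}oxolan‑2‑ol (both C2 epimers) | CC(C)(C)[Si](OC[C@H]1[C@@H](Cc2ccc(OCc3ccccc3)c(OC)c2)C(O)O[C@@H]1c1ccc(OCc2ccccc2)c(OC)c1)(c1ccccc1)c1ccccc1 | intermediate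
15 | tert‑butyl{[(2S,3R,4R)‑2‑Ar‑4‑(Ar‑methyl)oxolan‑3‑yl]methoxy}diphenylsilane | CC(C)(C)[Si](OC[C@H]1[C@@H](Cc2ccc(OCc3ccccc3)c(OC)c2)CO[C@@H]1c1ccc(OCc2ccccc2)c(OC)c1)(c1ccccc1)c1ccccc1 | intermediate
16 | [(2S,3R,4R)‑2‑Ar‑4‑(Ar‑methyl)oxolan‑3‑yl]methanol | OC[C@H]1[C@@H](Cc2ccc(OCc3ccccc3)c(OC)c2)CO[C@@H]1c1ccc(OCc2ccccc2)c(OC)c1 | intermediate
17 | octadecanoyl chloride | CCCCCCCCCCCCCCCCCC(=O)Cl | starting material
18 | [(2S,3R,4R)‑2‑Ar‑4‑(Ar‑methyl)oxolan‑3‑yl]methyl octadecanoate | CCCCCCCCCCCCCCCCCC(=O)OC[C@H]1[C@@H](Cc2ccc(OCc3ccccc3)c(OC)c2)CO[C@@H]1c1ccc(OCc2ccccc2)c(OC)c1 | intermediate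
19 | [(2S,3R,4R)‑2‑(4‑hydroxy‑3‑methoxyphenyl)‑4‑[(4‑hydroxy‑3‑methoxyphenyl)methyl]oxolan‑3‑yl]methyl octadecanoate | CCCCCCCCCCCCCCCCCC(=O)OC[C@H]1[C@@H](Cc2ccc(O)c(OC)c2)CO[C@@H]1c1ccc(O)c(OC)c1 | target

**Step count and risks**

Total step count: 11. Longest linear sequence: 11 steps (1 and 2 to 19).

Steps most likely to fail:

1. Step 4. The auxiliary and the resident C4 center may be a mismatched pair, which would lower the facial selectivity of the aldol addition, and lactonization next to the cis benzyl group may be slow. Fallback (sets out from 4, returns at 11): the C4 center is set after the ring instead of before it. Acid 4 would be activated as its mixed pivalic anhydride F1 and coupled with 6 (conditions of step 3) to the unsaturated imide F2, which has no stereocenter beside the auxiliary. Boron enolization would give the Z‑boron dienolate F3, which should add to 1 at its α‑carbon under pure auxiliary control to the syn‑aldol adduct F4. Lactonization onto the conjugated ester would give the α‑benzylidene lactone F5. Hydrogenation of the exocyclic alkene (H2, Pd/C poisoned with Ph2S, EtOAc, which spares benzyl ethers and the benzylic lactone C–O bond) from the face anti to the C3 acyl group would set C4 cis to it and give 11.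

2. Step 5. The new primary alkoxide may migrate onto the lactone carbonyl (translactonization), the lactone may be over‑reduced, or the oxazolidinone ring may be opened at the hindered imide. Fallback (sets out from 11, returns at 12): LiOH/H2O2 in THF/H2O at 0 °C would cleave the imide to the lactone carboxylic acid F6 (any opened lactone recloses on acidification, since only the C5 carboxyl can reach O1). BH3·SMe2 in THF at 0 °C would then reduce the acid chemoselectively beside the lactone under non‑basic conditions, giving 12.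

3. Step 8. The Lewis acid may ionize the benzylic C2–O1 bond of the electron‑rich aryl oxolane, with epimerization at C2 or Friedel–Crafts closure onto the benzyl ring. Fallback (sets out from 13, returns at 15): LiBH4 in THF would open lactone 13 to the 1,4‑diol F7. The primary hydroxyl would be tosylated selectively (TsCl, pyridine, 0 °C) to the monotosylate F8. KOt‑Bu in THF would close the same O1–C5 bond by a 5‑exo‑tet Williamson substitution with retention at C2, giving 15 without any Lewis acid.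

Further compounds
F1 | step 4 | (3E)‑4‑Ar‑3‑(methoxycarbonyl)but‑3‑enoic 2,2‑dimethylpropanoic anhydride | CC(C)(C)C(=O)OC(=O)C/C(=C\c1ccc(OCc2ccccc2)c(OC)c1)C(=O)OC
F2 | step 4 | methyl (2E)‑2‑(Ar‑methylidene)‑4‑[(4S)‑4‑benzyl‑2‑oxo‑1,3‑oxazolidin‑3‑yl]‑4‑oxobutanoate | COC(=O)/C(=C/c1ccc(OCc2ccccc2)c(OC)c1)CC(=O)N1[C@@H](Cc2ccccc2)COC1=O
F3 | step 4 | Z‑configured dibutylboron dienolate of F2 | CCCCB(CCCC)O/C(=C\C(=C/c1ccc(OCc2ccccc2)c(OC)c1)C(=O)OC)N1[C@@H](Cc2ccccc2)COC1=O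
F4 | step 4 | methyl (2E,3S)‑2‑(Ar‑methylidene)‑3‑[(S)‑Ar(hydroxy)methyl]‑4‑[(4S)‑4‑benzyl‑2‑oxo‑1,3‑oxazolidin‑3‑yl]‑4‑oxobutanoate | O=C(N1[C@@H](Cc2ccccc2)COC1=O)[C@H]([C@H](O)c1ccc(OCc2ccccc2)c(OC)c1)/C(=C\c1ccc(OCc2ccccc2)c(OC)c1)C(=O)OC
F5 | step 4 | (4S)‑4‑benzyl‑3‑{[(2S,3S,4E)‑2‑Ar‑4‑(Ar‑methylidene)‑5‑oxooxolan‑3‑yl]carbonyl}‑1,3‑oxazolidin‑2‑one | O=C(N1[C@@H](Cc2ccccc2)COC1=O)[C@H]1/C(=C\c2ccc(OCc3ccccc3)c(OC)c2)C(=O)O[C@@H]1c1ccc(OCc2ccccc2)c(OC)c1
F6 | step 5 | (2S,3S,4R)‑2‑Ar‑4‑(Ar‑methyl)‑5‑oxooxolane‑3‑carboxylic acid | OC(=O)[C@H]1[C@@H](Cc2ccc(OCc3ccccc3)c(OC)c2)C(=O)O[C@@H]1c1ccc(OCc2ccccc2)c(OC)c1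
F7 | step 8 | (1S,2R,3R)‑1‑Ar‑3‑(Ar‑methyl)‑2‑{[tert‑butyl(diphenyl)silyl]oxymethyl}butane‑1,4‑diol | CC(C)(C)[Si](OC[C@H]([C@H](O)c1ccc(OCc2ccccc2)c(OC)c1)[C@@H](Cc1ccc(OCc2ccccc2)c(OC)c1)CO)(c1ccccc1)c1ccccc1
F8 | step 8 | (2R,3R,4S)‑4‑Ar‑2‑(Ar‑methyl)‑3‑{[tert‑butyl(diphenyl)silyl]oxymethyl}‑4‑hydroxybutyl 4‑methylbenzenesulfonate | CC(C)(C)[Si](OC[C@H]([C@H](O)c1ccc(OCc2ccccc2)c(OC)c1)[C@@H](Cc1ccc(OCc2ccccc2)c(OC)c1)COS(=O)(=O)c1ccc(C)cc1)(c1ccccc1)c1ccccc1
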